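## Retrosynthetic overview

1. The skipped diene is cut at the CH2–CH= bond between the two side-chain alkenes (Pd-catalysed alkenyl–allyl coupling). This gives a chromene allylic chloride and the (E)-alkenylzirconocene of silylated (S)-dehydrolinalool, made from geraniol by Sharpless epoxidation and epoxy chloride elimination.
2. The C3=C4 bond of the 2H-chromene is traced back to a chroman-3-one (reduction, dehydration), and the enoate handle of the side chain to an aldehyde (Wittig).
3. Key disconnection: ring atom C4 is taken out of the pyran ring. The chroman-3-one is made from a 2,2-disubstituted benzofuran-3(2H)-one by one-carbon insertion between C3 and the arene carbon, forming C3–C4 and C4–C4a.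
4. Feature on which this rests: C2 of the chromene is a quaternary, non-enolisable ether carbon (O1, CH3, side chain, C3) that is hard to set directly. In the five-membered furanone ring the same carbon lies between O1 and the C3 ketone, is acidic, and can be quaternised by asymmetric Michael addition to acrolein; the ring atom then lacking is exactly C4.
5. Ring order: benzene ring purchased (4-methoxy-2-methylphenol); furanone ring closed by O-alkylation (step 5); furanone ring enlarged to the pyranone ring (step 8).

Key step: step 8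

Remark on the chemistry (assumption): commercial 4-methoxy-2-methylphenol replaces 2-methylhydroquinone as the arene source, because the free hydroquinone would be expected to acylate para to the methyl group and a silyl ether would not survive the acylation; the sense of induction in step 6 is assigned by analogy, and the pseudoenantiomeric catalyst would be used if the opposite sense were found.

Handling remark: from compound 16 onwards the 2H-chromenes are kept from light and strong heat, since electrocyclic ring opening to the o-quinone methide would racemise C2.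

## Route

Step 1
Reactants: 1 4-methoxy-2-methylphenol
Product: 3 1-(2-hydroxy-5-methoxy-3-methylphenyl)propan-1-one, via aryl propanoate 2 (not isolated)
Conditions: EtCO2H, BF3·OEt2, 100 °C; aq. NaOAc work-up
Reagents that add atoms: propionic acid, CCC(=O)O
Why: BF3 promotes O-acylation and then Fries rearrangement of the aryl propanoate, so the acyl group should enter the only free position ortho to the phenol oxygen (para is blocked by OMe), where the ketone is held as a boron chelate.

Step 2
Reactants: 3 1-(2-hydroxy-5-methoxy-3-methylphenyl)propan-1-one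
Product: 4 1-(2,5-dihydroxy-3-methylphenyl)propan-1-one
Conditions: BBr3, CH2Cl2, −78 → 0 °C; MeOH, then H2O
Reagents that add atoms: none
Why: Lewis-acid cleavage of the aryl methyl ether by BBr3 (bromide attacks the O-methyl group) should free the 5-OH at a stage where only a robust hydroxy ketone is present.

Step 3
Reactants: 4 1-(2,5-dihydroxy-3-methylphenyl)propan-1-one
Product: 5 1-[2-hydroxy-3-methyl-5-(triisopropylsilyloxy)phenyl]propan-1-one
Conditions: i-Pr3SiCl (1.05 equiv), imidazole, DMF, 0 °C → rt
Reagents that add atoms: triisopropylsilyl chloride, CC(C)[Si](Cl)(C(C)C)C(C)C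
Why: Chemoselective silylation, because the 5-OH is unhindered whereas the 2-OH is hydrogen-bonded to the ketone and flanked by the methyl group, so the bulky silyl chloride should protect only the former.

Step 4
Reactants: 5 1-[2-hydroxy-3-methyl-5-(triisopropylsilyloxy)phenyl]propan-1-one
Product: 6 2-bromo-1-[2-hydroxy-3-methyl-5-(triisopropylsilyloxy)phenyl]propan-1-one (racemic)
Conditions: CuBr2 (2.1 equiv), EtOAc/CHCl3, reflux
Reagents that add atoms: copper dibromide (CuBr2), Br[Cu]Br
Why: α-Bromination of the aryl ethyl ketone through its copper enolate; every ring position ortho or para to the free phenol is substituted, so nuclear bromination should not compete.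

Step 5
Reactants: 6 2-bromo-1-[2-hydroxy-3-methyl-5-(triisopropylsilyloxy)phenyl]propan-1-one
Product: 7 2,7-dimethyl-5-(triisopropylsilyloxy)-1-benzofuran-3(2H)-one (racemic)
Conditions: K2CO3, acetone, rt, argon
Reagents that add atoms: none
Why: Intramolecular Williamson etherification (5-exo-tet attack of the phenoxide on the α-bromo ketone) closes the furanone ring; C2 is formed racemic here and is reset through the enolate in step 6.

Step 6
Reactants: 7 2,7-dimethyl-5-(triisopropylsilyloxy)-1-benzofuran-3(2H)-one; 8 acrolein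
Product: 9 3-[(2S)-2,7-dimethyl-3-oxo-5-(triisopropylsilyloxy)-2,3-dihydro-1-benzofuran-2-yl]propanal
Conditions: acrolein (1.5 equiv), 9-O-(9-phenanthryl)cupreidine (10 mol%), CH2Cl2, −25 °C
Reagents that add atoms: none
Why: Enantioselective organocatalytic Michael addition, in which the quinuclidine nitrogen deprotonates C2 (acidic between the C3 ketone and O1), the ion-paired enolate is oriented by the 6'-OH hydrogen-bond donor that also activates acrolein, and C–C bond formation on one enolate face sets the quaternary C2 centre (S) under catalyst control.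

Step 7
Reactants: 9 3-[(2S)-2,7-dimethyl-3-oxo-5-(triisopropylsilyloxy)-2,3-dihydro-1-benzofuran-2-yl]propanal; 10 ethyl 2-(triphenylphosphoranylidene)propanoate
Product: 11 ethyl (2E)-2-methyl-5-[(2S)-2,7-dimethyl-3-oxo-5-(triisopropylsilyloxy)-2,3-dihydro-1-benzofuran-2-yl]pent-2-enoate
Conditions: CH2Cl2, rt
Reagents that add atoms: none
Why: Wittig olefination with a stabilised ylide should give the (E)-trisubstituted enoate and should touch only the aldehyde, the hindered aryl ketone next to the quaternary carbon being far less reactive.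

Step 8
Reactants: 11 ethyl (2E)-2-methyl-5-[(2S)-2,7-dimethyl-3-oxo-5-(triisopropylsilyloxy)-2,3-dihydro-1-benzofuran-2-yl]pent-2-enoate
Product: 13 ethyl (2E)-2-methyl-5-[(2S)-2,8-dimethyl-3-oxo-6-(triisopropylsilyloxy)-3,4-dihydro-2H-chromen-2-yl]pent-2-enoate, via C4-trimethylsilyl ketone 12 (not isolated)
Conditions: Me3SiCHN2 (2 M in hexanes, 2 equiv), Sc(OTf)3 (15 mol%), CH2Cl2, −40 → 0 °C; then 1 M HCl, THF, rt
Reagents that add atoms: trimethylsilyldiazomethane, C[Si](C)(C)C=[N+]=[N-]
Why: Proposed new method: Sc(OTf)3 coordinates the C3 carbonyl, the diazo carbon adds to C3 to give a β-diazonium alkoxide, and loss of N2 is coupled with a 1,2-shift of the electron-rich arene carbon (ortho to the ring oxygen) from C3 to the new carbon, so that C3–C4 and C4–C4a form in one operation; the closest known reaction type is the Lewis-acid-promoted trimethylsilyldiazomethane homologation of 1-indanones to 2-tetralones and of other cyclic ketones (Tiffeneau–Demjanov-type ring expansion), not yet shown on a 2,2-disubstituted benzofuran-3(2H)-one. The pyranone ring is not closed by a cyclisation but arises by enlargement of the furanone ring from five to six members through this aryl shift. No stereocentre is created in the isolated product, since the silyl-bearing C4 of 12 is lost on protodesilylation, and C2, which is quaternary and never a reacting centre, should keep its S configuration. The step needs chemoselectivity for the ketone over the trisubstituted enoate, which Lewis-acid activation at low temperature should secure because dipolar cycloaddition of the diazo reagent to an α-methyl-β-alkyl enoate is slow, and it needs a single insertion, which the hindered α-silyl ketone 12 flanked by the quaternary C2 should secure. Aryl migration is expected to be preferred, because the arene carbon is stabilised by the ortho oxygen and the bulky silyl group should lie anti to the quaternary C2, which places the aryl bond anti to the leaving N2. Should C2 migrate in part, the chroman-4-one formed would be separated or carried on, since reduction and dehydration lead to the same chromene when C2 bears no hydrogen.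

Step 9
Reactants: 13 ethyl (2E)-2-methyl-5-[(2S)-2,8-dimethyl-3-oxo-6-(triisopropylsilyloxy)-3,4-dihydro-2H-chromen-2-yl]pent-2-enoate
Product: 14 ethyl (2E)-5-[(2S)-3-hydroxy-2,8-dimethyl-6-(triisopropylsilyloxy)-3,4-dihydro-2H-chromen-2-yl]-2-methylpent-2-enoate (mixture of C3 epimers)
Conditions: NaBH4, MeOH, −10 °C
Reagents that add atoms: none
Why: Hydride reduction of the ketone with NaBH4; the α-methyl-β-alkyl enoate should not be reduced at low temperature, and the C3 epimer mixture is of no consequence because C3 becomes sp2 in the next step.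

Step 10
Reactants: 14 ethyl (2E)-5-[(2S)-3-hydroxy-2,8-dimethyl-6-(triisopropylsilyloxy)-3,4-dihydro-2H-chromen-2-yl]-2-methylpent-2-enoate
Product: 16 ethyl (2E)-5-[(2S)-2,8-dimethyl-6-(triisopropylsilyloxy)-2H-chromen-2-yl]-2-methylpent-2-enoate, via C3 sulfamate salt 15 (not isolated)
Conditions: Burgess reagent (MeO2C–N(−)–SO2–N(+)Et3), toluene, rt → 50 °C, dark
Reagents that add atoms: none
Why: Burgess dehydration (syn-elimination of the sulfamate); C2 has no hydrogen, so elimination can only take a benzylic C4–H and should give the styrene-type C3=C4 bond of the 2H-chromene without ionisation at C3.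

Step 11
Reactants: 16 ethyl (2E)-5-[(2S)-2,8-dimethyl-6-(triisopropylsilyloxy)-2H-chromen-2-yl]-2-methylpent-2-enoate
Product: 17 (2E)-5-[(2S)-2,8-dimethyl-6-(triisopropylsilyloxy)-2H-chromen-2-yl]-2-methylpent-2-en-1-ol
Conditions: i-Bu2AlH (DIBAL-H, 2.5 equiv), CH2Cl2, −78 °C; aq. KNaC4H4O6 (Rochelle salt)
Reagents that add atoms: none
Why: 1,2-Reduction of the conjugated ester with i-Bu2AlH should give the (E)-allylic alcohol, the chromene and the aryl silyl ether being inert to the hydride.

Step 12
Reactants: 17 (2E)-5-[(2S)-2,8-dimethyl-6-(triisopropylsilyloxy)-2H-chromen-2-yl]-2-methylpent-2-en-1-ol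
Product: 18 (2S)-2-[(3E)-5-chloro-4-methylpent-3-en-1-yl]-2,8-dimethyl-6-(triisopropylsilyloxy)-2H-chromene
Conditions: N-chlorosuccinimide, Me2S, CH2Cl2, −20 → 0 °C
Reagents that add atoms: N-chlorosuccinimide, ClN1C(=O)CCC1=O
Why: Corey–Kim chlorination, in which the alkoxysulfonium ion is displaced by chloride at the primary carbon, should give the allylic chloride without allylic transposition or loss of the E geometry.

Step 13
Reactants: 19 geraniol
Product: 20 [(2S,3S)-3-methyl-3-(4-methylpent-3-en-1-yl)oxiran-2-yl]methanol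
Conditions: Ti(OiPr)4 (5 mol%), L-(+)-diethyl tartrate (6 mol%), t-BuOOH, 4 Å MS, CH2Cl2, −20 °C
Reagents that add atoms: tert-butyl hydroperoxide, CC(C)(C)OO
Why: Sharpless asymmetric epoxidation; the hydroxyl-directed titanium tartrate catalyst epoxidises only the allylic 2,3-double bond, and the (2R,3R)-tartrate ligand is the one that gives the (2S,3S)-epoxy alcohol, whose C3 becomes the carbinol centre of the side chain.

Step 14
Reactants: 20 [(2S,3S)-3-methyl-3-(4-methylpent-3-en-1-yl)oxiran-2-yl]methanol
Product: 21 (2S,3R)-3-(chloromethyl)-2-methyl-2-(4-methylpent-3-en-1-yl)oxirane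
Conditions: PPh3, CCl4, NaHCO3, reflux
Reagents that add atoms: tetrachloromethane, ClC(Cl)(Cl)Cl
Why: Appel chlorination of the primary alcohol under buffered conditions should leave the epoxide and both of its stereocentres untouched (the descriptor at the CH carbon changes only because CH2Cl outranks the ring carbon).

Step 15
Reactants: 21 (2S,3R)-3-(chloromethyl)-2-methyl-2-(4-methylpent-3-en-1-yl)oxirane
Product: 22 (3S)-3,7-dimethyloct-6-en-1-yn-3-ol
Conditions: n-BuLi (3.2 equiv), THF, −78 → −20 °C; H2O
Reagents that add atoms: none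
Why: Base-induced double elimination of a 2,3-epoxy chloride (lithiation α to chlorine opens the epoxide to a chloroalkenyl alkoxide, then loss of HCl gives the alkyne); the C–O bond at the quaternary carbon is never broken, so the S configuration of the tertiary propargylic alcohol follows from the epoxide.

Step 16
Reactants: 22 (3S)-3,7-dimethyloct-6-en-1-yn-3-ol
Product: 23 triethyl{[(3S)-3,7-dimethyloct-6-en-1-yn-3-yl]oxy}silane
Conditions: Et3SiOTf, 2,6-lutidine, CH2Cl2, −78 → 0 °C
Reagents that add atoms: triethylsilyl trifluoromethanesulfonate, CC[Si](CC)(CC)OS(=O)(=O)C(F)(F)F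
Why: Silylation of the hindered tertiary alcohol with the silyl triflate masks the acidic OH before hydrozirconation and installs a group that is removed together with the aryl silyl ether at the end.

Step 17
Reactants: 23 triethyl{[(3S)-3,7-dimethyloct-6-en-1-yn-3-yl]oxy}silane; 18 (2S)-2-[(3E)-5-chloro-4-methylpent-3-en-1-yl]-2,8-dimethyl-6-(triisopropylsilyloxy)-2H-chromene
Product: 25 (2S)-2-[(3E,6E,8S)-4,8,12-trimethyl-8-(triethylsilyloxy)trideca-3,6,11-trien-1-yl]-2,8-dimethyl-6-(triisopropylsilyloxy)-2H-chromene, via alkenylzirconocene 24 (not isolated)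
Conditions: 23 (1.3 equiv), Cp2Zr(H)Cl (1.4 equiv), THF, rt; then 18, Pd(PPh3)4 (5 mol%), THF, rt, dark
Reagents that add atoms: none
Why: Hydrozirconation adds Zr–H syn across the terminal alkyne with zirconium at the terminal carbon (the trisubstituted alkene is much slower), and the Negishi alkenyl–allyl coupling through a π-allylpalladium intermediate should join the alkenyl group to the less hindered CH2 terminus with retention of both alkene geometries, giving the skipped (E,E)-diene.

Step 18
Reactants: 25 (2S)-2-[(3E,6E,8S)-4,8,12-trimethyl-8-(triethylsilyloxy)trideca-3,6,11-trien-1-yl]-2,8-dimethyl-6-(triisopropylsilyloxy)-2H-chromene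
Product: 26 (2S)-2-[(3E,6E,8S)-8-hydroxy-4,8,12-trimethyltrideca-3,6,11-trien-1-yl]-2,8-dimethyl-2H-chromen-6-ol (target)
Conditions: Bu4NF (3 equiv), THF, 0 °C → rt, dark
Reagents that add atoms: none
Why: Fluoride-induced cleavage of both silyl ethers should free the phenol and the tertiary allylic alcohol without touching the stereocentres, the chromene or the diene.

## Compound list

1 | 4-methoxy-2-methylphenol | COc1ccc(O)c(C)c1 | starting material
2 | 4-methoxy-2-methylphenyl propanoate | CCC(=O)Oc1ccc(OC)cc1C | intermediate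
3 | 1-(2-hydroxy-5-methoxy-3-methylphenyl)propan-1-one | CCC(=O)c1cc(OC)cc(C)c1O | intermediate
4 | 1-(2,5-dihydroxy-3-methylphenyl)propan-1-one | CCC(=O)c1cc(O)cc(C)c1O | intermediate
5 | 1-[2-hydroxy-3-methyl-5-(triisopropylsilyloxy)phenyl]propan-1-one | CCC(=O)c1cc(O[Si](C(C)C)(C(C)C)C(C)C)cc(C)c1O | intermediate
6 | 2-bromo-1-[2-hydroxy-3-methyl-5-(triisopropylsilyloxy)phenyl]propan-1-one (racemic) | CC(Br)C(=O)c1cc(O[Si](C(C)C)(C(C)C)C(C)C)cc(C)c1O | intermediate
7 | 2,7-dimethyl-5-(triisopropylsilyloxy)-1-benzofuran-3(2H)-one (racemic) | CC1C(=O)c2cc(O[Si](C(C)C)(C(C)C)C(C)C)cc(C)c2O1 | intermediate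
8 | acrolein | C=CC=O | starting material
9 | 3-[(2S)-2,7-dimethyl-3-oxo-5-(triisopropylsilyloxy)-2,3-dihydro-1-benzofuran-2-yl]propanal | O=CCC[C@@]1(C)C(=O)c2cc(O[Si](C(C)C)(C(C)C)C(C)C)cc(C)c2O1 | intermediate
10 | ethyl 2-(triphenylphosphoranylidene)propanoate | CCOC(=O)C(C)=P(c1ccccc1)(c1ccccc1)c1ccccc1 | starting material
11 | ethyl (2E)-2-methyl-5-[(2S)-2,7-dimethyl-3-oxo-5-(triisopropylsilyloxy)-2,3-dihydro-1-benzofuran-2-yl]pent-2-enoate | CCOC(=O)/C(C)=C/CC[C@@]1(C)C(=O)c2cc(O[Si](C(C)C)(C(C)C)C(C)C)cc(C)c2O1 | intermediate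
12 | ethyl (2E)-2-methyl-5-[(2S)-2,8-dimethyl-3-oxo-6-(triisopropylsilyloxy)-4-(trimethylsilyl)-3,4-dihydro-2H-chromen-2-yl]pent-2-enoate (C4 epimers) | CCOC(=O)/C(C)=C/CC[C@@]1(C)C(=O)C([Si](C)(C)C)c2cc(O[Si](C(C)C)(C(C)C)C(C)C)cc(C)c2O1 | intermediate
13 | ethyl (2E)-2-methyl-5-[(2S)-2,8-dimethyl-3-oxo-6-(triisopropylsilyloxy)-3,4-dihydro-2H-chromen-2-yl]pent-2-enoate | CCOC(=O)/C(C)=C/CC[C@@]1(C)C(=O)Cc2cc(O[Si](C(C)C)(C(C)C)C(C)C)cc(C)c2O1 | intermediate
14 | ethyl (2E)-5-[(2S)-3-hydroxy-2,8-dimethyl-6-(triisopropylsilyloxy)-3,4-dihydro-2H-chromen-2-yl]-2-methylpent-2-enoate (C3 epimers) | CCOC(=O)/C(C)=C/CC[C@@]1(C)C(O)Cc2cc(O[Si](C(C)C)(C(C)C)C(C)C)cc(C)c2O1 | intermediate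
15 | triethylammonium salt of the C3 N-(methoxycarbonyl)sulfamate of 14 | CCOC(=O)/C(C)=C/CC[C@@]1(C)C(OS(=O)(=O)[N-]C(=O)OC)Cc2cc(O[Si](C(C)C)(C(C)C)C(C)C)cc(C)c2O1.CC[NH+](CC)CC | intermediate
16 | ethyl (2E)-5-[(2S)-2,8-dimethyl-6-(triisopropylsilyloxy)-2H-chromen-2-yl]-2-methylpent-2-enoate | CCOC(=O)/C(C)=C/CC[C@@]1(C)C=Cc2cc(O[Si](C(C)C)(C(C)C)C(C)C)cc(C)c2O1 | intermediate
17 | (2E)-5-[(2S)-2,8-dimethyl-6-(triisopropylsilyloxy)-2H-chromen-2-yl]-2-methylpent-2-en-1-ol | OC/C(C)=C/CC[C@@]1(C)C=Cc2cc(O[Si](C(C)C)(C(C)C)C(C)C)cc(C)c2O1 | intermediate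
18 | (2S)-2-[(3E)-5-chloro-4-methylpent-3-en-1-yl]-2,8-dimethyl-6-(triisopropylsilyloxy)-2H-chromene | ClC/C(C)=C/CC[C@@]1(C)C=Cc2cc(O[Si](C(C)C)(C(C)C)C(C)C)cc(C)c2O1 | intermediate
19 | geraniol | CC(C)=CCC/C(C)=C/CO | starting material
20 | [(2S,3S)-3-methyl-3-(4-methylpent-3-en-1-yl)oxiran-2-yl]methanol | CC(C)=CCC[C@]1(C)O[C@H]1CO | intermediate
21 | (2S,3R)-3-(chloromethyl)-2-methyl-2-(4-methylpent-3-en-1-yl)oxirane | CC(C)=CCC[C@]1(C)O[C@H]1CCl | intermediate
22 | (3S)-3,7-dimethyloct-6-en-1-yn-3-ol | CC(C)=CCC[C@](C)(O)C#C | intermediate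
23 | triethyl{[(3S)-3,7-dimethyloct-6-en-1-yn-3-yl]oxy}silane | CC(C)=CCC[C@](C)(O[Si](CC)(CC)CC)C#C | intermediate
24 | chlorobis(cyclopentadienyl)[(1E,3S)-3,7-dimethyl-3-(triethylsilyloxy)octa-1,6-dien-1-yl]zirconium | CC(C)=CCC[C@](C)(O[Si](CC)(CC)CC)/C=C/[Zr](Cl)(C1C=CC=C1)C1C=CC=C1 | intermediate
25 | (2S)-2-[(3E,6E,8S)-4,8,12-trimethyl-8-(triethylsilyloxy)trideca-3,6,11-trien-1-yl]-2,8-dimethyl-6-(triisopropylsilyloxy)-2H-chromene | CC(C)=CCC[C@](C)(O[Si](CC)(CC)CC)/C=C/C/C(C)=C/CC[C@@]1(C)C=Cc2cc(O[Si](C(C)C)(C(C)C)C(C)C)cc(C)c2O1 | intermediate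
26 | (2S)-2-[(3E,6E,8S)-8-hydroxy-4,8,12-trimethyltrideca-3,6,11-trien-1-yl]-2,8-dimethyl-2H-chromen-6-ol | CC(C)=CCC[C@](C)(O)/C=C/C/C(C)=C/CC[C@@]1(C)C=Cc2cc(O)cc(C)c2O1 | target

## Step count and risks

Total step count: 18. Longest linear sequence: 14 steps (steps 1–12, 17 and 18, from 1 to 26).

Steps most likely to fail:

1. Step 8 (ring expansion). The carbonyl addition may be sluggish on the donor-substituted ketone, the quaternary C2 may migrate in competition with the aryl group, the diazo reagent may add to the enoate, or a second insertion may occur. The fallback sets out from 11 and uses known chemistry. A Takai–Lombardo methylenation (Zn, CH2Br2, TiCl4, THF/CH2Cl2), which leaves esters alone, would give the exocyclic alkene ethyl (2E)-2-methyl-5-[(2S)-2,7-dimethyl-3-methylidene-5-(triisopropylsilyloxy)-2,3-dihydro-1-benzofuran-2-yl]pent-2-enoate F1. Treatment of this alkene with PhI(OH)OTs in aqueous methanol would then bring about the known oxidative ring expansion of 1-methylidene benzocycloalkanes: trivalent iodine adds to the alkene, the solvent adds to the benzylic carbon, and the aryl group shifts with loss of PhI. The product should be chromanone 13, where the route is rejoined.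

2. Step 6 (asymmetric Michael addition). Facial discrimination may be poor for a 2-methyl pronucleophile, the benzofuranone may be deprotonated too slowly by the amine catalyst, or acrolein may polymerise. The fallback sets out from 7 and sets the quaternary centre by allylation instead of conjugate addition. O-Acylation with allyl chloroformate (Et3N, THF, 0 °C) would give the enol carbonate 2,7-dimethyl-5-(triisopropylsilyloxy)-1-benzofuran-3-yl prop-2-en-1-yl carbonate F2. Decarboxylative asymmetric allylic alkylation of the Tsuji–Trost type (Pd2(dba)3, the enantiomer of a tert-butyl phosphinooxazoline ligand that leads to the 2S product, toluene, rt) would give (2S)-2,7-dimethyl-2-(prop-2-en-1-yl)-5-(triisopropylsilyloxy)-1-benzofuran-3(2H)-one F3. Hydroboration and oxidation (9-BBN, THF, then NaBO3·4H2O) would give (2S)-2-(3-hydroxypropyl)-2,7-dimethyl-5-(triisopropylsilyloxy)-1-benzofuran-3(2H)-one F4. Dess–Martin oxidation of this alcohol would return aldehyde 9.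

3. Step 17 (alkenyl–allyl coupling). Transmetalation from the hindered alkenylzirconocene next to the quaternary carbinol carbon may be slow, or C–C bond formation may occur at the wrong terminus of the π-allyl intermediate. The fallback sets out from 18 and 23 and makes the (E)-alkene by a directed reduction instead of a hydrometalation. Copper-mediated coupling of the terminal alkyne of 23 with chloride 18 (CuI, K2CO3, NaI, DMF, rt) would give the skipped enyne (2S)-2-[(3E,8S)-4,8,12-trimethyl-8-(triethylsilyloxy)trideca-3,11-dien-6-yn-1-yl]-2,8-dimethyl-6-(triisopropylsilyloxy)-2H-chromene F5. Bu4NF would remove both silyl groups to give (2S)-2-[(3E,8S)-8-hydroxy-4,8,12-trimethyltrideca-3,11-dien-6-yn-1-yl]-2,8-dimethyl-2H-chromen-6-ol F6. The hydroxyl-directed trans-hydroalumination of the propargylic alcohol (NaAlH2(OCH2CH2OMe)2, Red-Al, THF, 0 °C → rt) would then give the (E)-allylic alcohol, which is target 26.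

## Further compounds

F1 | step 8 | ethyl (2E)-2-methyl-5-[(2S)-2,7-dimethyl-3-methylidene-5-(triisopropylsilyloxy)-2,3-dihydro-1-benzofuran-2-yl]pent-2-enoate | CCOC(=O)/C(C)=C/CC[C@@]1(C)C(=C)c2cc(O[Si](C(C)C)(C(C)C)C(C)C)cc(C)c2O1
F2 | step 6 | 2,7-dimethyl-5-(triisopropylsilyloxy)-1-benzofuran-3-yl prop-2-en-1-yl carbonate | C=CCOC(=O)Oc1c(C)oc2c(C)cc(O[Si](C(C)C)(C(C)C)C(C)C)cc12
F3 | step 6 | (2S)-2,7-dimethyl-2-(prop-2-en-1-yl)-5-(triisopropylsilyloxy)-1-benzofuran-3(2H)-one | C=CC[C@@]1(C)C(=O)c2cc(O[Si](C(C)C)(C(C)C)C(C)C)cc(C)c2O1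
F4 | step 6 | (2S)-2-(3-hydroxypropyl)-2,7-dimethyl-5-(triisopropylsilyloxy)-1-benzofuran-3(2H)-one | OCCC[C@@]1(C)C(=O)c2cc(O[Si](C(C)C)(C(C)C)C(C)C)cc(C)c2O1
F5 | step 17 | (2S)-2-[(3E,8S)-4,8,12-trimethyl-8-(triethylsilyloxy)trideca-3,11-dien-6-yn-1-yl]-2,8-dimethyl-6-(triisopropylsilyloxy)-2H-chromene | CC(C)=CCC[C@](C)(O[Si](CC)(CC)CC)C#CC/C(C)=C/CC[C@@]1(C)C=Cc2cc(O[Si](C(C)C)(C(C)C)C(C)C)cc(C)c2O1
F6 | step 17 | (2S)-2-[(3E,8S)-8-hydroxy-4,8,12-trimethyltrideca-3,11-dien-6-yn-1-yl]-2,8-dimethyl-2H-chromen-6-ol | CC(C)=CCC[C@](C)(O)C#CC/C(C)=C/CC[C@@]1(C)C=Cc2cc(O)cc(C)c2O1
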